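## Retrosynthetic overview

1. The last operation is reduction of the C7' carbonyl of cage keto lactone 23. Before it, ring C (C8–C9–C11–C4'–C3a') and ring E (C8–C12–C6'–C5'–C4'–C3a') are cut together at C8–C3a' and C12–C6'.
2. These two bonds come from a thermal intramolecular [4+2] reaction of 22: the C6'=C7'–C7a'=C3a' diene of a dearomatised 5,7-dihydroxy-4,6-dimethylphthalide (ring D with lactone F) adds to the exocyclic C8=C12 alkene of ring B. The enabling feature is the quaternary C4' (methyl + C11): it freezes ring D as a cyclohexa-2,4-dienone and ties diene to alkene through only C11 and C9. This is a closed-shell copy of the radical ring reconstruction presumed for the natural bicyclo[2.2.2]octane.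
3. C11–C4' comes from a dearomative conjugate addition of phthalide 18 to α-methylene ketone 20; C8=C12 from methylenation of the resulting ketone.
4. Rings A/B (11) come from (−)-myrtenyl acetate: allylic oxidation, cuprate methylation (C10), Mannich reaction (C11), Z-acrylate, then acid-induced cyclobutane opening with lactonisation (ring A by strain release).
5. Ring order: B (chiral pool) → A → D/F (aromatic, separate branch) → C and E together.

Key step: step 17

Locants: C1=C2–C3(=O)–O–C4(Me)2 is the ring A lactone, C5–C10 ring B, C11 the CH2 between C9 and ring D, C12 the CH2 on C8. Phthalide-derived carbons carry primes as in 5,7-dihydroxy-4,6-dimethylphthalide (C1' lactone C=O, C3' OCH2, C3a', C4'–C7', C7a').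

Remark (assumption): the vinylogous acids 21–23 are drawn as 7'-enol/5'-ketone tautomers, which interconvert freely. The aminomethyl-bearing centre of 6–11 and 19 is drawn in one configuration but is inconsequential, since it becomes sp2 in 20.

## Route

Step 1
Reactants: 1 (1R)-(−)-myrtenyl acetate
Product: 2 4-oxomyrtenyl acetate (ring enone; bridgeheads unchanged)
Conditions: t-BuOOH (70% aq.), Rh2(cap)4 (1 mol %), K2CO3 (0.5 equiv), CH2Cl2, rt
Reagents that add atoms: tert-butyl hydroperoxide, CC(C)(C)OO
Why: Allylic oxidation by a peroxyl-radical chain (dirhodium caprolactamate/TBHP) should attack the only reactive ring allylic CH2 (the future C8; the acetoxymethyl C–H bonds are deactivated and the bridgehead is protected by Bredt strain) and give the conjugated enone without touching the two stereocentres.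

Step 2
Reactants: 2 4-oxomyrtenyl acetate
Product: 3 hydroxymethyl enone
Conditions: K2CO3 (0.2 equiv), MeOH, 0 °C
Reagents that add atoms: none
Why: Transesterification frees the primary alcohol, because an acyloxy group γ to the enone would be lost reductively in the cuprate step.

Step 3
Reactants: 3 hydroxymethyl enone
Product: 4 TBS ether of 3
Conditions: TBSCl, imidazole, DMF, rt
Reagents that add atoms: tert-butyldimethylsilyl chloride, CC(C)(C)[Si](C)(C)Cl
Why: Standard silylation gives an ether that tolerates the organocuprate.

Step 4
Reactants: 4 TBS ether of 3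
Product: 6 β-amino ketone (4-methyl anti, 4-CH2OTBS syn to the CMe2 bridge; 3-CH2NMe2), via TMS enol ether 5 (not isolated)
Conditions: MeLi, CuI, TMSCl, THF, −78 °C; then CH2=NMe2 I (Eschenmoser's salt), CH2Cl2, 0 °C to rt; aq. NaHCO3
Reagents that add atoms: methyllithium (delivered as lithium dimethylcuprate), [Li]C; dimethyl(methylidene)ammonium iodide, C=[N+](C)C.[I-]
Why: Gilman 1,4-addition (TMSCl-accelerated) should occur on the enone face anti to the gem-dimethyl bridge, as with verbenone, so C10 carries methyl anti and CH2OTBS syn to that bridge, and the regiodefined silyl enol ether is then aminomethylated only at C9 (Mannich reaction).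

Step 5
Reactants: 6 β-amino ketone
Product: 7 primary alcohol
Conditions: HF·pyridine, THF, 0 °C to rt
Reagents that add atoms: none
Why: Fluoride desilylation under mildly acidic conditions keeps the β-amino ketone protonated and intact.

Step 6
Reactants: 7 primary alcohol
Product: 8 keto aldehyde
Conditions: (COCl)2, DMSO, CH2Cl2, −78 °C; Et3N
Reagents that add atoms: none
Why: Swern oxidation converts the neopentyl alcohol into a non-enolisable aldehyde while tertiary amine and ketone are inert.

Step 7
Reactants: 8 keto aldehyde
Product: 9 methyl (Z)-enoate
Conditions: (CF3CH2O)2P(O)CH2CO2Me, KN(SiMe3)2, 18-crown-6, THF, −78 °C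
Reagents that add atoms: methyl bis(2,2,2-trifluoroethyl)phosphonoacetate, COC(=O)CP(=O)(OCC(F)(F)F)OCC(F)(F)F
Why: Still–Gennari olefination should give the Z-enoate under kinetic control and prefers the aldehyde over the hindered ketone.

Step 8
Reactants: 9 methyl (Z)-enoate
Product: 10 (Z)-acrylic acid
Conditions: LiOH, THF/H2O, 0 °C to rt; 1 M HCl to pH 6
Reagents that add atoms: lithium hydroxide, [Li+].[OH-]
Why: Mild saponification leaves the Z-alkene and the β-amino ketone unchanged.

Step 9
Reactants: 10 (Z)-acrylic acid
Product: 11 cis-fused ε-lactone ketone with 9-CH2NMe2 (rings A and B)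
Conditions: TfOH (3 equiv), CH2Cl2, −20 to 0 °C; aq. NaHCO3
Reagents that add atoms: none
Why: Protonation of the ketone should trigger heterolysis of the strained cyclobutane bond between the α-bridgehead and CMe2 (the acid-induced fragmentation known for nopinone-type ketones), and the tertiary cation is captured by the cis-disposed Z-acrylic acid to close the seven-membered lactone, with the C5–H/C10–Me cis fusion fixed by the pinane.

Step 10
Reactants: 12 methyl 2,4-dihydroxy-3,6-dimethylbenzoate
Product: 13 methyl 5-formyl-2,4-dihydroxy-3,6-dimethylbenzoate
Conditions: Cl2CHOMe, TiCl4, CH2Cl2, 0 °C; H2O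
Reagents that add atoms: dichloromethyl methyl ether, COC(Cl)Cl; water, O
Why: Rieche formylation can only occur at the single free, doubly activated ring position.

Step 11
Reactants: 13 formyl ester
Product: 14 methyl 2,4-dihydroxy-3,5,6-trimethylbenzoate
Conditions: Et3SiH, TFA, rt
Reagents that add atoms: none
Why: Ionic hydrogenation reduces the electron-rich salicylaldehyde-type carbonyl to a methyl group.

Step 12
Reactants: 14 trimethyl ester
Product: 15 methyl 2,4-dimethoxy-3,5,6-trimethylbenzoate
Conditions: MeI, K2CO3, acetone, reflux
Reagents that add atoms: iodomethane, CI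
Why: Williamson etherification masks both phenols for the anion chemistry.

Step 13
Reactants: 15 dimethoxy ester
Product: 17 5,7-dimethoxy-4,6-dimethylphthalide, via hydroxymethyl ester 16 (not isolated)
Conditions: LiN(iPr)2, THF, −78 °C; 2-(phenylsulfonyl)-3-phenyloxaziridine; to rt; aq. NH4Cl
Reagents that add atoms: 2-(phenylsulfonyl)-3-phenyloxaziridine, O=S(=O)(N1OC1c1ccccc1)c1ccccc1
Why: Lateral lithiation occurs only at the methyl ortho to the ester (benzylic anion conjugated with the carbonyl); electrophilic hydroxylation and spontaneous lactonisation then give the phthalide.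

Step 14
Reactants: 17 dimethoxyphthalide
Product: 18 5,7-dihydroxy-4,6-dimethylphthalide
Conditions: BBr3, CH2Cl2, −78 to 0 °C; H2O
Reagents that add atoms: none
Why: BBr3 cleaves both aryl methyl ethers and leaves the lactone intact.

Step 15
Reactants: 11 lactone Mannich base; 18 5,7-dihydroxy-4,6-dimethylphthalide
Product: 21 dearomatised Michael adduct (8-ketone; C4' quaternary), via N-oxide 19 (not isolated), via enone 20 (not isolated)
Conditions: mCPBA, CH2Cl2, 0 °C to rt; aq. NaHCO3 wash; then 18, 9-O-benzylcupreine or 9-O-benzylcupreidine (1.1 equiv of the pseudo-enantiomer that furnishes 4'R, recovered by extraction), THF–CH2Cl2, −40 to −20 °C; 1 M HCl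
Reagents that add atoms: none
Why: Proposed new method: N-oxidation and Cope elimination release enone 20; the quinuclidine of the alkaloid deprotonates the most acidic phenol (O5') of 18, and the chiral ion pair adds through C4' (ortho to O5', the site used in alkylative dearomatisations of dimethylorsellinate-type resorcinols) to the unhindered CH2 terminus of 20 while the catalyst phenol hydrogen-bonds the enone carbonyl, so the catalyst rather than the remote ring-B centres should select the face of the planar phenoxide and set C4' (the alkaloid ether that gives 21 is chosen by trial), whereas C9 is set by protonation and equilibration α to the ketone (C11 equatorial, cis to C1); the closest known reaction types are cinchona-alkaloid-catalysed Michael additions of α-substituted cyclic β-keto esters to vinyl ketones that create quaternary centres, and base-mediated alkylative dearomatisation of acylresorcinols.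

Step 16
Reactants: 21 Michael adduct
Product: 22 8(12)-exocyclic alkene
Conditions: Ph3PCH3Br, KOtBu, THF (4 equiv ylide), 0 to 40 °C; 1 M HCl
Reagents that add atoms: methyltriphenylphosphonium bromide, C[P+](c1ccccc1)(c1ccccc1)c1ccccc1.[Br-]
Why: Wittig methylenation of the hindered 8-ketone (as practised on 8-oxodrimanes) should proceed while the first equivalent of ylide stores the vinylogous acid as its unreactive anion, and C9 stays in its thermodynamic configuration.

Step 17
Reactants: 22 8(12)-exocyclic alkene
Product: 23 cage cycloadduct (chelated enol of the 7'-keto lactone)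
Conditions: toluene (0.01 M), BHT, sealed tube, 150 °C
Reagents that add atoms: none
Why: On heating, 22 should undergo a concerted, asynchronous intramolecular Diels–Alder reaction in which the C6'=C7'(OH)–C7a'=C3a' diene of the cyclohexa-2,4-dienone (ring D, unable to re-aromatise because C4' is quaternary) adds to the exocyclic C8=C12 alkene. The closest known reaction type is the intramolecular Diels–Alder reaction of 6-alkenyl-6-alkylcyclohexa-2,4-dienones from alkylative or oxidative phenol dearomatisation, which gives bicyclo[2.2.2]octenones and, with a two-atom tether, isotwistanes. The C8–C3a' bond closes the five-membered ring C through the tether C9–C11, and the C12–C6' bond closes in the same event the cyclohexanone ring E (C8–C12–C6'–C5'–C4'–C3a'), the last ring of the skeleton, completing the bicyclo[2.2.2]octane. C8, C3a' and C6' are dictated by C4', because the alkene can only reach the diene face that carries C11 (the C4' methyl ends anti), and by C9, whose hydrogen must sit on the concave side so that rings B and C are cis-fused; the C4' epimer cannot attain this geometry. The step needs periselectivity over dienone dimerisation and over retro-ene loss of the side chain, secured by the fully substituted diene, high dilution and the lowest workable temperature, and regioselectivity (isotwistane, not twistane), secured by the short tether. The adduct is expected as the hydrogen-bonded enol.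

Step 18
Reactants: 23 cage cycloadduct
Product: 24 target CNP0295808.3
Conditions: Zn(BH4)2 (from ZnCl2 and NaBH4), Et2O–THF, −30 to 0 °C; aq. NH4Cl
Reagents that add atoms: none
Why: Zn(BH4)2 should reduce the keto tautomer as a zinc chelate between O7' and the lactone carbonyl (Oishi-type syn reduction); the chelate sits on the open C5'-carbonyl side, so hydride enters from the C12 side and gives the cis-β-hydroxy lactone with H-7' and H-7a' both facing the C8–C12 bridge, while the C5' ketone (between two quaternary carbons) and the unsaturated lactone are not reduced.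

## Compound list

1 | (1R)-(−)-myrtenyl acetate | CC(=O)OCC1=CC[C@H]2C[C@@H]1C2(C)C | starting material
2 | 4-oxomyrtenyl acetate, (6,6-dimethyl-4-oxobicyclo[3.1.1]hept-2-en-2-yl)methyl acetate | CC(=O)OCC1=CC(=O)[C@H]2C[C@@H]1C2(C)C | intermediate
3 | 4-(hydroxymethyl)-6,6-dimethylbicyclo[3.1.1]hept-3-en-2-one | OCC1=CC(=O)[C@H]2C[C@@H]1C2(C)C | intermediate
4 | TBS ether of 3 | CC(C)(C)[Si](C)(C)OCC1=CC(=O)[C@H]2C[C@@H]1C2(C)C | intermediate
5 | TMS enol ether after methyl addition (4-Me anti to the CMe2 bridge) | C[Si](C)(C)OC1=C[C@@](C)(CO[Si](C)(C)C(C)(C)C)[C@@H]2C[C@H]1C2(C)C | intermediate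
6 | 3-(dimethylaminomethyl)-4-(TBS-oxymethyl)-4,6,6-trimethylbicyclo[3.1.1]heptan-2-one | O=C1[C@H](CN(C)C)[C@@](C)(CO[Si](C)(C)C(C)(C)C)[C@@H]2C[C@H]1C2(C)C | intermediate
7 | primary alcohol from 6 | O=C1[C@H](CN(C)C)[C@@](C)(CO)[C@@H]2C[C@H]1C2(C)C | intermediate
8 | keto aldehyde | O=C1[C@H](CN(C)C)[C@@](C)(C=O)[C@@H]2C[C@H]1C2(C)C | intermediate
9 | methyl (Z)-enoate | O=C1[C@H](CN(C)C)[C@@](C)(/C=C\C(=O)OC)[C@@H]2C[C@H]1C2(C)C | intermediate
10 | (Z)-acrylic acid | O=C1[C@H](CN(C)C)[C@@](C)(/C=C\C(=O)O)[C@@H]2C[C@H]1C2(C)C | intermediate
11 | cis-fused ε-lactone cyclohexanone with 9-CH2NMe2 (C5–H cis to C10–Me) | CC1(C)OC(=O)C=C[C@@]2(C)[C@@H]1CCC(=O)[C@@H]2CN(C)C | intermediate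
12 | methyl 2,4-dihydroxy-3,6-dimethylbenzoate | COC(=O)c1c(O)c(C)c(O)cc1C | starting material
13 | methyl 5-formyl-2,4-dihydroxy-3,6-dimethylbenzoate | COC(=O)c1c(O)c(C)c(O)c(C=O)c1C | intermediate
14 | methyl 2,4-dihydroxy-3,5,6-trimethylbenzoate | COC(=O)c1c(O)c(C)c(O)c(C)c1C | intermediate
15 | methyl 2,4-dimethoxy-3,5,6-trimethylbenzoate | COC(=O)c1c(OC)c(C)c(OC)c(C)c1C | intermediate
16 | methyl 6-(hydroxymethyl)-2,4-dimethoxy-3,5-dimethylbenzoate (as lithium alkoxide) | COC(=O)c1c(OC)c(C)c(OC)c(C)c1CO | intermediate
17 | 5,7-dimethoxy-4,6-dimethylphthalide | O=C1OCc2c1c(OC)c(C)c(OC)c2C | intermediate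
18 | 5,7-dihydroxy-4,6-dimethylphthalide | O=C1OCc2c1c(O)c(C)c(O)c2C | intermediate
19 | N-oxide of 11 | CC1(C)OC(=O)C=C[C@@]2(C)[C@@H]1CCC(=O)[C@@H]2C[N+](C)(C)[O-] | intermediate
20 | 9-methylene-8-ketone (α-methylene ketone) | CC1(C)OC(=O)C=C[C@@]2(C)[C@@H]1CCC(=O)C2=C | intermediate
21 | dearomatised Michael adduct, 8-ketone (C11 on C9 cis to C1; C4' quaternary) | CC1(C)OC(=O)C=C[C@@]2(C)[C@@H]1CCC(=O)[C@H]2C[C@@]3(C)C(=O)C(C)=C(O)C4=C3COC4=O | intermediate
22 | 8(12)-exocyclic alkene (cycloaddition substrate) | CC1(C)OC(=O)C=C[C@@]2(C)[C@@H]1CCC(=C)[C@H]2C[C@@]3(C)C(=O)C(C)=C(O)C4=C3COC4=O | intermediate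
23 | cage cycloadduct, enol of the 7'-keto lactone | CC1(C)OC(=O)C=C[C@@]2(C)[C@@H]1CC[C@]13C[C@]4(C)C(=O)[C@](C)(C[C@@H]21)[C@]31COC(=O)C1=C4O | intermediate
24 | CNP0295808.3 | CC1(C)OC(=O)C=C[C@@]2(C)[C@@H]1CC[C@]13C[C@]4(C)C(=O)[C@](C)(C[C@@H]21)[C@]31COC(=O)[C@H]1[C@H]4O | target

## Step count and risks

Total step count: 18. Longest linear sequence: 13 steps (steps 1–9 and 15–18 from 1); the phthalide branch (steps 10–14) joins at step 15.

Steps most likely to fail:

1. Step 15 (dearomative conjugate addition). The alkaloid may discriminate the two faces of the phenoxide poorly when paired with the chiral enone. Attack through C6' or through oxygen may compete, and the acidic product may sequester the base. Fallback with known chemistry, setting out from 11: N-oxide elimination to 20 as above without the alkaloid. 1,4-Addition of TMSI (CH2Cl2, −78 °C) gives the allylic iodide silyl enol ether F1. SN2 C-allylation of the lithium phenoxide of 18 (LiOtBu, toluene–THF, 0 °C; the alkylative dearomatisation mode known for this class of resorcinols with allylic halides) gives the silyl enol ether adduct F2. Aqueous HCl/THF then gives 21 together with its C4' epimer F3, with no facial control expected. The two are separated, and the C4' epimer F3 is returned to the mixture by Cs2CO3/MeCN (retro-Michael/Michael equilibration). The fallback rejoins the route at 21.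

2. Step 17 (key cycloaddition). The forming C8–C3a' bond is 1,3-diaxial to C1 on ring B, which may raise the barrier until retro-ene cleavage of C11–C4' (with re-aromatisation) or dienone dimerisation takes over. Fallback, setting out from 22: a stepwise radical formal [4+2] with Mn(OAc)3·2H2O in degassed EtOH–AcOH at 60 °C. One-electron oxidation of the enolised dicarbonyl gives the C6' radical, which adds to the C12 terminus; the tertiary C8 radical closes onto C3a' (β-carbon of the butenolide), and the resulting dicarbonyl radical abstracts hydrogen from the solvent. No new isolable compound is made (F0), and the fallback rejoins the route at 23.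

3. Step 18 (carbonyl reduction). Hydride may enter from the more open C5'-carbonyl side, or C7a' may be protonated from the other face, giving C7'/C7a' epimers; strong enolisation may also stall the reduction. Fallback, setting out from 23: biocatalytic reduction with an NADPH-dependent ketoreductase chosen from a screening panel (glucose/glucose dehydrogenase recycling, pH 7 buffer with DMSO), the enzyme class that reduces this carbonyl in the natural pathway. No new compound is made (F0), and the fallback arrives at 24.

## Further compounds

F1 | step 15 | allylic iodide silyl enol ether from 20 | CC1(C)OC(=O)C=C[C@@]2(C)[C@@H]1CCC(O[Si](C)(C)C)=C2CI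
F2 | step 15 | C4'-allylated dienone silyl enol ether | CC1(C)OC(=O)C=C[C@@]2(C)[C@@H]1CCC(O[Si](C)(C)C)=C2C[C@@]3(C)C(=O)C(C)=C(O)C4=C3COC4=O
F3 | step 15 | C4' epimer of 21 | CC1(C)OC(=O)C=C[C@@]2(C)[C@@H]1CCC(=O)[C@H]2C[C@]3(C)C(=O)C(C)=C(O)C4=C3COC4=O
F0 | step 17 | none | none
F0 | step 18 | none | none
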